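## The problem

Atoms are numbered as in the daucane skeleton: C1 is the methyl-bearing fusion carbon, C4 the isopropyl carbinol, C5 the fusion CH, C6 the aroyloxy carbon, C7 a CH2, C8 and C9 the alkene carbons, and C10 the isovaleryloxy carbon.

- Target 27 is a cis-fused bicyclo[5.3.0]decane with five stereocentres: quaternary C1, tertiary carbinol C4, C5, and the secondary carbinols C6 and C10. The C4 hydroxyl lies on the face of the angular methyl and H5, the isopropyl group on the concave face. The C6 and C10 oxygens are cis to each other and syn to the cyclopentane.
- A synthesis must fuse a cyclopentane to a cycloheptene through a quaternary carbon. It must also tell apart two secondary alcohols flanking the ring fusion: one becomes an isovalerate allylic to the C8=C9 alkene, the other a 4-hydroxybenzoate.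
- The cis fusion gives a convex face that can act as a relay. C1/C5 can direct the oxygen at C4, the C4 substituents can direct hydride to C6, and the C6 substituent can direct hydride to C10.
- Several features are fragile. The C4 alcohol is β to C6, so a C6 carbonyl invites dehydration, retro-aldol cleavage and epimerisation at C5. The allylic C10 ester ionises under acid. The trisubstituted alkene excludes hydrogenolysis and unselective epoxidation. Hydrides strong enough to open an epoxide cannot be used once esters are present.
- The enabling feature is that C10 and C6 are carbinol carbons on the adjacent fusion atoms C1 and C5 and are bridged by C9, C8 and C7, with C8 carrying one extra carbon. The cycloheptene is therefore a cyclopentane 1,4-dialdehyde plus a 2-methylidenepropane-1,3-diyl unit.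
- Such a dialdehyde is the ozonolysis product of a fused cyclobutene, which makes the cis relation of the two formyl groups automatic.

## Retrosynthesis

**Esters and phenol.** Target 27 is opened at the aryl O–Si bond (26), then at the C10–O acyl bond (24 + 25) and at the C6–O acyl bond (23, from 19 + 22). The two ester bonds are cut at different oxidation levels of C10 rather than from a 6,10-diol. In 19 the C10 oxygen is a ketone, so the aroyl group can only go to C6; in 24 the only free secondary hydroxyl is at C10. This removes fifteen heavy atoms of side chain and leaves a bicyclic hydroxy enone. The forward steps are acylations of one secondary alcohol beside the inert tertiary C4 hydroxyl. The phenol travels as the silyl ether of 22 (from 20), which fluoride removes without touching the esters.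

**C10 carbinol and alkene position.** The C10–H bond of 24 is cut to enone 23. Conjugation with a C10 carbonyl whose other α-carbon (C1) is quaternary can only place the alkene at C8=C9, whereas direct isomerisation of an 8-methylidene diol would not distinguish C7 from C9. One stereocentre is removed. The forward 1,2-reduction must deliver hydride anti to the C6 ester.

**Telling C6 from C10.** Enone 19 is traced to the β,γ-unsaturated ketone 18 and then, by cutting the C6–H bond, to dione 17, the double oxidation product of triol 16. The neighbouring option is protection of one of the two secondary hydroxyls of 16 on steric grounds. The chosen cut rests instead on a structural difference: only the C6 carbonyl is β to the C4 hydroxyl, which can deliver hydride. It also makes the route independent of the carbinol configurations of 16. The precursor has two stereocentres fewer. The forward reaction requires that the dione survive unconjugated until it is reduced.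

**Seven-membered ring.** In 16 the bonds C9–C10 and C6–C7 are cut, leaving dialdehyde 14 and the four-carbon unit 15. A single ring-closing cut or a one-carbon ring expansion would leave a chain or a ring still to be built. This cut removes the ring, four carbons and both secondary carbinol centres at once, and the symmetry of 15 leaves no regiochemical question. The forward reaction must add twice, the second time intramolecularly, to a hindered and epimerisable cis-dialdehyde while tolerating a free tertiary alcohol.

**cis-Dialdehyde.** The two formyl carbons of 14 are reconnected as the alkene of cyclobutene 12 (ozonolysis retron). A cyclobutene fused to a cyclopentane can only be cis, so the relation that makes the annulation intramolecular is built in. The precursor is a stable bicyclic alcohol instead of a labile dialdehyde. The forward cleavage must be neutral.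

**C4.** The tertiary alcohol of 12 is cut at the C3–H bond (epoxide 11), at the epoxide C–O bonds (diene 10) and at the C4–isopropyl bond (enol triflate 9, ketone 7). Direct addition of an isopropyl nucleophile to 7 would be shorter, but it would come from the convex face and give the C4 epimer. Epoxidation from that face followed by hydride opening at C3 puts the oxygen where the target has it. This is done before the annulation rather than late on a masked C4 ketone, because the only other alkene is then the unreactive cyclobutene and the strong hydride is used before any ester exists. The forward steps need regioselective enolisation, transfer of a secondary alkyl group and exo-selective epoxidation.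

**Absolute configuration.** Ketone 7 is one enantiomer of racemic 4, reached through endo alcohol 5 and its enzymatic resolution to 6. No dependable enantioselective photocycloaddition of this enone is available, so a resolution at the cheapest stage is accepted. It costs three simple steps and half of an inexpensive intermediate.

**Bicyclo[3.2.0] core.** Ketone 4 comes from dichloride 3 by reductive elimination. Cutting C1–C10 and C5–C6 of 3 gives enone 1 and alkene 2, joined by a (2+2) photocycloaddition. That first step creates the quaternary carbon and the cis fusion from two commodity chemicals.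

## Roads not taken

**Alternative 1:** silylallene annulation on a quinone.
- **Cut:** C1–C2 and C4–C5 of the cyclopentane.
- **Forward key step:** a titanium Lewis acid would promote addition of the allene terminus of A2 to the methyl-bearing carbon of quinone A1. After a 1,2-silyl shift, the enolate carbon closes on the vinyl cation to give the cis-fused ene-dione A3.
- **Merits:** one step from two achiral compounds would deliver the cyclopentane, the quaternary C1, the cis fusion, the isopropyl group on C4, both ring carbonyls and the methyl-bearing alkene. In convergence it is clearly better than the chosen route, which needs ten steps to reach dialdehyde 14.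
- **Weak points:**
  - The carbocycle inherited from A1 is six-membered. One carbon must be inserted between the C10 carbonyl and the methyl-bearing carbon, a ring expansion that has to choose between two ketones and two migrating groups.
  - The allene must attack the more substituted quinone carbon, against the normal preference for the unsubstituted one.
  - The vinylsilane of A3 must still be turned into the C4 carbinol (protodesilylation, epoxidation, hydride), now beside an ene-dione.
  - The step is racemic.
- **Comparison:** the chosen plan gives the seven-membered ring and the C8 substitution by construction and fixes the absolute configuration before the expensive steps.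

**Alternative 2:** Prins–pinacol ring-enlarging annulation.
- **Cut:** C2–C3, plus the C1–C5 bond (made by a 1,2-shift of C5 from C10 to C1).
- **Forward key step:** a tin Lewis acid ionises the dimethyl acetal of cyclohexanol A4. The isopropenyl terminus attacks the oxocarbenium ion, and the tertiary cation at C1 triggers the pinacol shift, closing the cyclopentane and enlarging the six-membered ring to cycloheptanone A5.
- **Merits:** both rings, the quaternary C1 and the cis fusion arise in one stereospecific event. A5 also has C10 as a ketone and C6 as a silyl ether, so the two oxygens are differentiated from the start. In this respect it is better than the chosen plan, which needs the directed reduction of step 13 for the same purpose.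
- **Weak points:**
  - A5 lacks the C8 methyl and the C8=C9 alkene (dehydrogenation and a β-methylation sequence would be needed).
  - A5 carries an unwanted methoxy group at C3 and has C4 as a methine. Loss of methanol and the same epoxidation and hydride sequence as here would still be needed to make the C4 carbinol.
  - A4 has three stereocentres that must be set enantioselectively before the key step.
- **Comparison:** skeleton-forming power is equal or higher. The chosen plan brings in C8 with its extra carbon and both oxygens in the annulation itself, carries no superfluous functionality, and starts from much simpler materials.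

**Alternative 3:** Buchner ring expansion.
- **Cut:** C7–C8 and C8–C9; C8 is inserted into an arene bond.
- **Forward key step:** the rhodium carbenoid from A7 would cyclopropanate the only unsubstituted arene bond of indane A6, and the norcaradiene would open to cycloheptatriene A8.
- **Merits:** a cheap aromatic precursor, the C4 carbinol already in place (as in the chosen plan), oxygen at C6 and C10 from the two methoxy groups, and C8 introduced with a carbon handle.
- **Weak points:**
  - In A8 both fusion carbons are sp2. The angular methyl at C1 and the cis hydrogen at C5 would have to be introduced late on a planar dienone, with only C4 to direct them.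
  - The ester must be reduced to a methyl group over several steps.
  - Hydrolysis of the two enol ethers gives the same vinylogous diketone in which C6 and C10 are hard to tell apart.
  - Carbenoid addition to an electron-rich dimethoxyarene competes with insertion and ylide pathways, and hydrogen shifts in the cycloheptatriene can move the ester.
- **Comparison:** it reaches a functionalised seven-membered ring in fewer steps. The chosen plan sets the quaternary centre and the cis fusion in its first step and never has to create them on a flat ring.

Key step: step 11

Assumption: daucane numbering is used for all bicyclo[5.3.0] compounds; racemic compounds 3–5 are written with both enantiomers in one SMILES; the secondary ozonide 13 is a mixture at its two acetal carbons, which are left undefined; compounds 1, 2, 15, 20 and 25 and all reagents are commercial.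

## Route

Step 1
Reactants: 1 3-methylcyclopent-2-en-1-one; 2 (E)-1,2-dichloroethene
Product: 3 racemic cis-fused 6,7-dichloro-5-methylbicyclo[3.2.0]heptan-2-one (mixture of chlorine epimers)
Conditions: hν (medium-pressure Hg lamp, Pyrex filter), 2 (10 equiv), CH2Cl2, 0 °C
Reagents that add atoms: none
Why: Enone–alkene (2+2) photocycloaddition through the enone triplet and a 1,4-diradical; a cyclopentenone can only give the cis-fused bicyclo[3.2.0]heptanone, which fixes the later C1/C5 relation. The alkene is symmetrical and the chlorine configurations are irrelevant.

Step 2
Reactants: 3 racemic cis-fused 6,7-dichloro-5-methylbicyclo[3.2.0]heptan-2-one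
Product: 4 racemic (1R,5S)-5-methylbicyclo[3.2.0]hept-6-en-2-one
Conditions: Zn dust (activated), AcOH (cat.), EtOH, 75 °C
Reagents that add atoms: none
Why: Reductive 1,2-elimination of the vicinal dichloride by zinc; all chlorine epimers converge on the cyclobutene, which is the masked cis-dialdehyde.

Step 3
Reactants: 4 racemic (1R,5S)-5-methylbicyclo[3.2.0]hept-6-en-2-one
Product: 5 racemic (1R,2S,5S)-5-methylbicyclo[3.2.0]hept-6-en-2-ol (endo alcohol)
Conditions: NaBH4, MeOH, 0 °C
Reagents that add atoms: none
Why: Borohydride reduction; hydride attacks the convex face anti to the cyclobutene and should give the endo alcohol as one diastereomer, the substrate for the enzymatic resolution.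

Step 4
Reactants: 5 racemic (1R,2S,5S)-5-methylbicyclo[3.2.0]hept-6-en-2-ol
Product: 6 (1R,2S,5S)-5-methylbicyclo[3.2.0]hept-6-en-2-ol (the enantiomer left unacylated)
Conditions: Burkholderia cepacia lipase (immobilised), vinyl acetate, t-BuOMe, 30 °C, stopped just past half conversion; chromatography
Reagents that add atoms: none
Why: Lipase-catalysed kinetic resolution by transesterification; by the empirical size rule for secondary alcohols (bridgehead carbon large, ring CH2 medium) the (2R)-alcohol should be acetylated and the wanted (2S)-alcohol left behind. Alcohol and acetate are separated by chromatography.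

Step 5
Reactants: 6 (1R,2S,5S)-5-methylbicyclo[3.2.0]hept-6-en-2-ol
Product: 7 (1R,5S)-5-methylbicyclo[3.2.0]hept-6-en-2-one
Conditions: Dess–Martin periodinane, NaHCO3, CH2Cl2, 0 °C to rt
Reagents that add atoms: none
Why: Dess–Martin oxidation returns the ketone as a single enantiomer; its bridgehead centres cannot epimerise because a trans-fused bicyclo[3.2.0] skeleton is not accessible.

Step 6
Reactants: 7 (1R,5S)-5-methylbicyclo[3.2.0]hept-6-en-2-one
Product: 9 (1R,5S)-5-methylbicyclo[3.2.0]hepta-2,6-dien-2-yl trifluoromethanesulfonate, via lithium dienolate 8 (not isolated)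
Conditions: LiN(SiMe3)2, THF, −78 °C; then PhNTf2, −78 to 0 °C
Reagents that add atoms: N-phenylbis(trifluoromethanesulfonimide), O=S(=O)(N(c1ccccc1)S(=O)(=O)C(F)(F)F)C(F)(F)F
Why: Kinetic enolisation and O-triflation; deprotonation can only occur at the C3 methylene, because an enolate toward the bridgehead would put a double bond at the cyclobutene fusion, so the enol triflate is regiodefined.

Step 7
Reactants: 9 (1R,5S)-5-methylbicyclo[3.2.0]hepta-2,6-dien-2-yl trifluoromethanesulfonate
Product: 10 (1R,5S)-5-methyl-2-(propan-2-yl)bicyclo[3.2.0]hepta-2,6-diene
Conditions: i-PrZnBr, PdCl2(dppf) (5 mol %; dppf = 1,1'-bis(diphenylphosphino)ferrocene), THF, 50 °C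
Reagents that add atoms: isopropylzinc bromide, CC(C)[Zn]Br
Why: Negishi cross-coupling of an alkenyl triflate; the wide bite angle of dppf makes reductive elimination faster than β-hydride elimination, so the secondary alkyl group should be transferred without isomerisation to n-propyl.

Step 8
Reactants: 10 (1R,5S)-5-methyl-2-(propan-2-yl)bicyclo[3.2.0]hepta-2,6-diene
Product: 11 (1R,2S,4R,6S)-6-methyl-2-(propan-2-yl)-3-oxatricyclo[4.2.0.0^2,4]oct-7-ene (exo epoxide, oxygen anti to the cyclobutene)
Conditions: m-CPBA (1.05 equiv), NaHCO3, CH2Cl2, −20 to 0 °C
Reagents that add atoms: 3-chloroperoxybenzoic acid, OOC(=O)c1cccc(Cl)c1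
Why: Prilezhaev epoxidation; the trisubstituted cyclopentene is far more nucleophilic than the 1,2-disubstituted cyclobutene, and the peracid approaches the convex face anti to the four-membered ring. The oxygen that becomes the C4 hydroxyl is thus placed cis to the angular methyl and H5.

Step 9
Reactants: 11 (1R,2S,4R,6S)-6-methyl-2-(propan-2-yl)-3-oxatricyclo[4.2.0.0^2,4]oct-7-ene
Product: 12 (1R,2S,5S)-5-methyl-2-(propan-2-yl)bicyclo[3.2.0]hept-6-en-2-ol
Conditions: LiEt3BH, THF, 0 °C to rt; aqueous NH4Cl
Reagents that add atoms: none
Why: SN2 opening of the trisubstituted epoxide by the trialkylborohydride at the secondary carbon C3 leaves the C4–O bond untouched, so the tertiary alcohol keeps the configuration set in step 8 (hydroxyl convex, isopropyl concave).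

Step 10
Reactants: 12 (1R,2S,5S)-5-methyl-2-(propan-2-yl)bicyclo[3.2.0]hept-6-en-2-ol
Product: 14 (1R,2R,3S)-3-hydroxy-1-methyl-3-(propan-2-yl)cyclopentane-1,2-dicarbaldehyde, via secondary ozonide 13 (not isolated)
Conditions: O3, CH2Cl2, −78 °C; then PPh3, −78 °C to rt; used crude at once
Reagents that add atoms: ozone, [O-][O+]=O
Why: Ozonolysis with reductive work-up; cleavage of the cyclobutene turns its two carbons into formyl groups that are necessarily cis, and the neutral conditions should leave the epimerisable C5 centre and the β-hydroxy aldehyde intact.

Step 11
Reactants: 14 (1R,2R,3S)-3-hydroxy-1-methyl-3-(propan-2-yl)cyclopentane-1,2-dicarbaldehyde; 15 3-chloro-2-(chloromethyl)prop-1-ene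
Product: 16 (1R,4S,5S,6R,10S)-dauc-8(14)-ene-4,6,10-triol (cis-fused 3-isopropyl-8a-methyl-6-methylidenedecahydroazulene-3,4,8-triol; drawn as the expected cis-6,10-diol)
Conditions: In powder (3 equiv), NaI (0.2 equiv), THF–H2O (1:1), 0.01 M, slow addition of 14 and 15, 25–35 °C
Reagents that add atoms: none
Why: Indium inserts into one allylic C–Cl bond of 15 (iodide-assisted) and the allylindium adds to one formyl group of 14 through a six-membered cyclic transition state with allyl transposition; a second insertion and an intramolecular 7-exo-trig carbonyl allylation of the other formyl group then close the cycloheptane, so C9–C10 and C6–C7 form in one flask and the symmetry of 15 makes α- and γ-attack equivalent. The closest known reaction type is the aqueous indium or tin Barbier allylation of aldehydes with 2-(halomethyl)allyl halides used as isobutene dianion equivalents, including double allylation of dicarbonyl compounds, and the related (3+4) annulation of 1,4-dicarbonyls with 2-methylidenepropane-1,3-diyl reagents. Ring closure is possible only because the formyl groups are held cis on adjacent cyclopentane carbons, a relation fixed by the cyclobutene of 12; high dilution favours it over oligomerisation. The near-neutral aqueous medium should avoid epimerisation at C5 and retro-aldol loss of the C4 carbinol, and it tolerates the unprotected tertiary alcohol. Of the two new stereocentres, the one formed in the first, intermolecular addition is set by the adjacent ring stereocentre (Felkin–Anh approach anti to the larger ring branch); the one formed in the ring closure is set by indium bridging the first alkoxide and the second carbonyl oxygen, which should hold both C–O bonds on one face and give a cis-6,10-diol. Neither configuration is relied upon, because step 12 erases both and any mixture of carbinol epimers converges. The selectivity needed is chemoselectivity for aldehydes and for cyclisation over intermolecular reaction, and it rests on the reactivity of allylindium reagents and on the cis-dialdehyde geometry.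

Step 12
Reactants: 16 (1R,4S,5S,6R,10S)-dauc-8(14)-ene-4,6,10-triol
Product: 17 (1R,4S,5R)-4-hydroxydauc-8(14)-ene-6,10-dione
Conditions: Dess–Martin periodinane (3 equiv), pyridine, CH2Cl2, 0 °C to rt; used without chromatography
Reagents that add atoms: none
Why: Dess–Martin oxidation of both secondary carbinols (the tertiary one is inert) under buffered conditions that should not move the exocyclic alkene; it removes the two carbinol centres of the annulation, so every diastereomer of 16 gives one dione.

Step 13
Reactants: 17 (1R,4S,5R)-4-hydroxydauc-8(14)-ene-6,10-dione
Product: 19 (1R,4S,5S,6R)-4,6-dihydroxydauc-8-en-10-one, via 6-hydroxy-8(14)-en-10-one 18 (not isolated)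
Conditions: Me4NBH(OAc)3, MeCN–AcOH (1:1), −30 to 0 °C; aqueous potassium sodium tartrate; then 1,8-diazabicyclo[5.4.0]undec-7-ene (0.2 equiv), CH2Cl2, rt
Reagents that add atoms: none
Why: Evans–Saksena hydroxyl-directed reduction: the triacetoxyborohydride exchanges onto the C4 hydroxyl and delivers hydride only to the β-carbonyl C6, on the face next to H5 and away from the concave isopropyl group, which should set 6R. The untouched C10 ketone, flanked by the quaternary C1, then draws the methylidene into conjugation under amine base and places the alkene at C8=C9.

Step 14
Reactants: 20 4-hydroxybenzoic acid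
Product: 22 4-[(tert-butyldimethylsilyl)oxy]benzoic acid, via bis-silylated acid 21 (not isolated)
Conditions: t-BuMe2SiCl (2.3 equiv), imidazole, DMF, rt; then AcOH–THF–H2O, rt
Reagents that add atoms: tert-butyldimethylsilyl chloride, CC(C)(C)[Si](C)(C)Cl
Why: Silylation of both acidic groups, then hydrolysis of the much more labile silyl ester under mild acid, which leaves the aryl silyl ether.

Step 15
Reactants: 19 (1R,4S,5S,6R)-4,6-dihydroxydauc-8-en-10-one; 22 4-[(tert-butyldimethylsilyl)oxy]benzoic acid
Product: 23 (1R,4S,5S,6R)-4-hydroxy-10-oxodauc-8-en-6-yl 4-[(tert-butyldimethylsilyl)oxy]benzoate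
Conditions: N,N'-dicyclohexylcarbodiimide, 4-(dimethylamino)pyridine, CH2Cl2, rt to 40 °C
Reagents that add atoms: none
Why: Steglich esterification; only the secondary C6 hydroxyl can be acylated, since the tertiary C4 hydroxyl is inert and C10 is still a ketone, so no choice between two secondary alcohols arises.

Step 16
Reactants: 23 (1R,4S,5S,6R)-4-hydroxy-10-oxodauc-8-en-6-yl 4-[(tert-butyldimethylsilyl)oxy]benzoate
Product: 24 (1R,4S,5S,6R,10S)-4,10-dihydroxydauc-8-en-6-yl 4-[(tert-butyldimethylsilyl)oxy]benzoate
Conditions: NaBH4, CeCl3·7H2O, MeOH, −78 °C
Reagents that add atoms: none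
Why: Luche 1,2-reduction of the enone; hydride is expected on the face anti to the C6 aroyloxy group and the cyclopentane ring, which gives the 10S alcohol cis to the C6 ester.

Step 17
Reactants: 24 (1R,4S,5S,6R,10S)-4,10-dihydroxydauc-8-en-6-yl 4-[(tert-butyldimethylsilyl)oxy]benzoate; 25 3-methylbutanoyl chloride
Product: 26 (1R,4S,5S,6R,10S)-4-hydroxy-10-[(3-methylbutanoyl)oxy]dauc-8-en-6-yl 4-[(tert-butyldimethylsilyl)oxy]benzoate
Conditions: 25, pyridine, 4-(dimethylamino)pyridine (cat.), CH2Cl2, 0 °C to rt
Reagents that add atoms: none
Why: Nucleophile-catalysed acylation of the only secondary alcohol left; the hindered tertiary C4 hydroxyl should not react.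

Step 18
Reactants: 26 (1R,4S,5S,6R,10S)-4-hydroxy-10-[(3-methylbutanoyl)oxy]dauc-8-en-6-yl 4-[(tert-butyldimethylsilyl)oxy]benzoate
Product: 27 (1R,4S,5S,6R,10S)-4-hydroxy-10-[(3-methylbutanoyl)oxy]dauc-8-en-6-yl 4-hydroxybenzoate (CNP0086724.3)
Conditions: Bu4NF, AcOH (1:1), THF, 0 °C
Reagents that add atoms: none
Why: Fluoride cleavage of the aryl silyl ether, which is far more labile than the two carboxylic esters; acetic acid buffers the phenoxide so that neither ester should migrate or hydrolyse.

## Compound list

1 | 3-methylcyclopent-2-en-1-one | CC1=CC(=O)CC1 | starting material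
2 | (E)-1,2-dichloroethene | Cl/C=C/Cl | starting material
3 | racemic cis-fused 6,7-dichloro-5-methylbicyclo[3.2.0]heptan-2-one (chlorine epimers) | ClC1C(Cl)[C@]2(C)CCC(=O)[C@@H]21.ClC1C(Cl)[C@@]2(C)CCC(=O)[C@H]21 | intermediate
4 | racemic (1R,5S)-5-methylbicyclo[3.2.0]hept-6-en-2-one | C1=C[C@]2(C)CCC(=O)[C@@H]21.C1=C[C@@]2(C)CCC(=O)[C@H]21 | intermediate
5 | racemic (1R,2S,5S)-5-methylbicyclo[3.2.0]hept-6-en-2-ol (endo) | C1=C[C@]2(C)CC[C@H](O)[C@@H]21.C1=C[C@@]2(C)CC[C@@H](O)[C@H]21 | intermediate
6 | (1R,2S,5S)-5-methylbicyclo[3.2.0]hept-6-en-2-ol | C1=C[C@]2(C)CC[C@H](O)[C@@H]21 | intermediate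
7 | (1R,5S)-5-methylbicyclo[3.2.0]hept-6-en-2-one | C1=C[C@]2(C)CCC(=O)[C@@H]21 | intermediate
8 | lithium (1R,5S)-5-methylbicyclo[3.2.0]hepta-2,6-dien-2-olate | C1=C[C@]2(C)CC=C([O-])[C@@H]21.[Li+] | intermediate
9 | (1R,5S)-5-methylbicyclo[3.2.0]hepta-2,6-dien-2-yl trifluoromethanesulfonate | C1=C[C@]2(C)CC=C(OS(=O)(=O)C(F)(F)F)[C@@H]21 | intermediate
10 | (1R,5S)-5-methyl-2-(propan-2-yl)bicyclo[3.2.0]hepta-2,6-diene | C1=C[C@]2(C)CC=C(C(C)C)[C@@H]21 | intermediate
11 | (1R,2S,4R,6S)-6-methyl-2-(propan-2-yl)-3-oxatricyclo[4.2.0.0^2,4]oct-7-ene | C1=C[C@]2(C)C[C@H]3O[C@@]3(C(C)C)[C@@H]21 | intermediate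
12 | (1R,2S,5S)-5-methyl-2-(propan-2-yl)bicyclo[3.2.0]hept-6-en-2-ol | C1=C[C@]2(C)CC[C@](O)(C(C)C)[C@@H]21 | intermediate
13 | secondary ozonide of 12 (1,2,4-trioxolane bridging C6 and C10) | O1C(OO3)[C@]2(C)CC[C@](O)(C(C)C)[C@@H]2C13 | intermediate
14 | (1R,2R,3S)-3-hydroxy-1-methyl-3-(propan-2-yl)cyclopentane-1,2-dicarbaldehyde | O=C[C@]1(C)CC[C@](O)(C(C)C)[C@@H]1C=O | intermediate
15 | 3-chloro-2-(chloromethyl)prop-1-ene | ClCC(=C)CCl | starting material
16 | (1R,4S,5S,6R,10S)-dauc-8(14)-ene-4,6,10-triol | C=C1C[C@H](O)[C@]2(C)CC[C@](O)(C(C)C)[C@@H]2[C@H](O)C1 | intermediate
17 | (1R,4S,5R)-4-hydroxydauc-8(14)-ene-6,10-dione | C=C1CC(=O)[C@]2(C)CC[C@](O)(C(C)C)[C@@H]2C(=O)C1 | intermediate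
18 | (1R,4S,5S,6R)-4,6-dihydroxydauc-8(14)-en-10-one | C=C1CC(=O)[C@]2(C)CC[C@](O)(C(C)C)[C@@H]2[C@H](O)C1 | intermediate
19 | (1R,4S,5S,6R)-4,6-dihydroxydauc-8-en-10-one | CC1=CC(=O)[C@]2(C)CC[C@](O)(C(C)C)[C@@H]2[C@H](O)C1 | intermediate
20 | 4-hydroxybenzoic acid | OC(=O)c1ccc(O)cc1 | starting material
21 | tert-butyldimethylsilyl 4-[(tert-butyldimethylsilyl)oxy]benzoate | CC(C)(C)[Si](C)(C)OC(=O)c1ccc(O[Si](C)(C)C(C)(C)C)cc1 | intermediate
22 | 4-[(tert-butyldimethylsilyl)oxy]benzoic acid | OC(=O)c1ccc(O[Si](C)(C)C(C)(C)C)cc1 | intermediate
23 | (1R,4S,5S,6R)-4-hydroxy-10-oxodauc-8-en-6-yl 4-[(tert-butyldimethylsilyl)oxy]benzoate | CC1=CC(=O)[C@]2(C)CC[C@](O)(C(C)C)[C@@H]2[C@H](OC(=O)c2ccc(O[Si](C)(C)C(C)(C)C)cc2)C1 | intermediate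
24 | (1R,4S,5S,6R,10S)-4,10-dihydroxydauc-8-en-6-yl 4-[(tert-butyldimethylsilyl)oxy]benzoate | CC1=C[C@H](O)[C@]2(C)CC[C@](O)(C(C)C)[C@@H]2[C@H](OC(=O)c2ccc(O[Si](C)(C)C(C)(C)C)cc2)C1 | intermediate
25 | 3-methylbutanoyl chloride | CC(C)CC(Cl)=O | starting material
26 | (1R,4S,5S,6R,10S)-4-hydroxy-10-[(3-methylbutanoyl)oxy]dauc-8-en-6-yl 4-[(tert-butyldimethylsilyl)oxy]benzoate | CC1=C[C@H](OC(=O)CC(C)C)[C@]2(C)CC[C@](O)(C(C)C)[C@@H]2[C@H](OC(=O)c2ccc(O[Si](C)(C)C(C)(C)C)cc2)C1 | intermediate
27 | (1R,4S,5S,6R,10S)-4-hydroxy-10-[(3-methylbutanoyl)oxy]dauc-8-en-6-yl 4-hydroxybenzoate | CC1=C[C@H](OC(=O)CC(C)C)[C@]2(C)CC[C@](O)(C(C)C)[C@@H]2[C@H](OC(=O)c2ccc(O)cc2)C1 | target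

## Step count and least certain steps

Total step count: 18. Longest linear sequence: 17 steps (steps 1–13 and 15–18; step 14 is a one-step side branch).

**Step 11 (key step).** The second allylic chloride may be consumed intermolecularly or by protonolysis before ring closure, insertion into the second C–Cl bond may be slow, and the cis-dialdehyde may epimerise at C5 or fragment by retro-aldol reaction before it is trapped. Fallback: the two bonds are made in separate operations. Starting from 14, a mono-allylation with one equivalent of indium and an excess of 15 at 0 °C without iodide should stop at (1R,2R,5S)-2-[(1S)-4-chloro-1-hydroxy-3-methylidenebutyl]-5-hydroxy-2-methyl-5-(propan-2-yl)cyclopentane-1-carbaldehyde F1 (drawn as the C10 adduct, in equilibrium with its lactol; the C6 regioisomer would close to the same ring). The remaining allylic chloride is then closed onto the other formyl group by a Nozaki–Hiyama–Kishi-type allylation with CrCl2 in THF at high dilution, returning to the route at 16.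

**Step 12.** The doubly β,γ-unsaturated dione may slip into conjugation on either side, which would merge C6 and C10 into one vinylogous diketone; it may also epimerise at C5 or open by retro-aldol cleavage of C4–C5. The second oxidation may be slow if the first hydroxy ketone rests as a bridged hemiketal. Fallback: the dione is avoided, which is usable when the annulation has delivered the 6R carbinol. Starting from 16, phenylboronic acid (PhB(OH)2, molecular sieves, CH2Cl2) ties the 4,6-diol as the cyclic boronate (1R,4S,5S,6R,10S)-dauc-8(14)-ene-4,6,10-triol 4,6-O-phenylboronate F2. Dess–Martin oxidation of the only free hydroxyl gives the 10-oxo boronate F3, the amine base moves the alkene to give the dauc-8-en-10-one boronate F4, and diethanolamine releases the diol, returning to the route at 19.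

**Step 13.** Exchange of the hindered tertiary hydroxyl onto boron may be incomplete, undirected reduction may reach C10, or hydride may arrive on the other face of C6. Fallback for the stereochemical failure: starting from 17, the same reduction and isomerisation would then give (1R,4S,5S,6S)-4,6-dihydroxydauc-8-en-10-one F5. Its C6 hydroxyl is esterified with inversion by a Mitsunobu reaction with acid 22 (PPh3, diisopropyl azodicarboxylate, toluene), which forms the C6–O bond by SN2 displacement instead of acylation and returns to the route at 23.

**Step 16.** Facial selectivity at C10 may be poor, since the convex face carries the angular methyl next to the carbonyl, and some conjugate reduction may occur. Fallback: substrate control is replaced by catalyst control. Starting from 23, a Corey–Bakshi–Shibata reduction with catecholborane and (R)-1-methyl-3,3-diphenyltetrahydro-1H,3H-pyrrolo[1,2-c][1,3,2]oxazaborole (the quaternary C1 side taken as the large group) should give 24 directly. No new compound is involved.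

**Step 8.** The strained cyclobutene may compete for the peracid, attack may occur in part on the endo face, and the trisubstituted epoxide may rearrange under acid. Fallback: the C4–O bond is formed by a radical instead of an electrophilic process. Starting from 10, a Mukaiyama hydration (Co(acac)2, PhSiH3, O2, i-PrOH) transfers a hydrogen atom to C3, and the tertiary C4 radical is trapped by oxygen on the convex face. This returns to the route at 12 and bypasses 11.

## Further compounds

F1 | step 11 | (1R,2R,5S)-2-[(1S)-4-chloro-1-hydroxy-3-methylidenebutyl]-5-hydroxy-2-methyl-5-(propan-2-yl)cyclopentane-1-carbaldehyde | ClCC(=C)C[C@H](O)[C@]1(C)CC[C@](O)(C(C)C)[C@@H]1C=O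
F2 | step 12 | (1R,4S,5S,6R,10S)-dauc-8(14)-ene-4,6,10-triol 4,6-O-phenylboronate | C=C1C[C@H](O)[C@]2(C)CC[C@](O3)(C(C)C)[C@@H]2[C@H](OB3c4ccccc4)C1
F3 | step 12 | (1R,4S,5S,6R)-4,6-dihydroxydauc-8(14)-en-10-one 4,6-O-phenylboronate | C=C1CC(=O)[C@]2(C)CC[C@](O3)(C(C)C)[C@@H]2[C@H](OB3c4ccccc4)C1
F4 | step 12 | (1R,4S,5S,6R)-4,6-dihydroxydauc-8-en-10-one 4,6-O-phenylboronate | CC1=CC(=O)[C@]2(C)CC[C@](O3)(C(C)C)[C@@H]2[C@H](OB3c4ccccc4)C1
F5 | step 13 | (1R,4S,5S,6S)-4,6-dihydroxydauc-8-en-10-one | CC1=CC(=O)[C@]2(C)CC[C@](O)(C(C)C)[C@@H]2[C@@H](O)C1
F0 | step 16 | none | none
F0 | step 8 | none | none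
A1 | alternative 1 | 2,6-dimethyl-1,4-benzoquinone | CC1=CC(=O)C=C(C)C1=O
A2 | alternative 1 | trimethyl(4-methylpenta-1,2-dien-3-yl)silane | C=C=C([Si](C)(C)C)C(C)C
A3 | alternative 1 | cis-fused 6,7a-dimethyl-3-(propan-2-yl)-2-(trimethylsilyl)-3a,7a-dihydro-1H-indene-4,7-dione | CC=1C(=O)[C@]2(C)CC([Si](C)(C)C)=C(C(C)C)[C@@H]2C(=O)C=1
A4 | alternative 2 | 3-[(tert-butyldimethylsilyl)oxy]-2-(1,1-dimethoxy-3-methylbutan-2-yl)-1-(prop-1-en-2-yl)cyclohexan-1-ol (either carbinol epimer) | C=C(C)C1(O)CCC[C@@H](O[Si](C)(C)C(C)(C)C)[C@H]1[C@H](C(C)C)C(OC)OC
A5 | alternative 2 | cis-fused 6-[(tert-butyldimethylsilyl)oxy]-3-methoxy-1-methyl-4-(propan-2-yl)bicyclo[5.3.0]decan-10-one (daucane numbering) | C1CC(=O)[C@]2(C)C[C@@H](OC)[C@@H](C(C)C)[C@@H]2[C@H](O[Si](C)(C)C(C)(C)C)C1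
A6 | alternative 3 | 4,7-dimethoxy-1-(propan-2-yl)-1-[(triethylsilyl)oxy]indane | COc1ccc(OC)c2c1CC[C@]2(O[Si](CC)(CC)CC)C(C)C
A7 | alternative 3 | ethyl diazoacetate | CCOC(=O)C=[N+]=[N-]
A8 | alternative 3 | ethyl 1-isopropyl-4,8-dimethoxy-1-(triethylsilyloxy)-1,2,3,6-tetrahydroazulene-6-carboxylate | CCOC(=O)[C@H]1C=C(OC)C2=C(C(OC)=C1)[C@@](O[Si](CC)(CC)CC)(C(C)C)CC2
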